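**Retrosynthetic overview**
1. Enabling feature: ring A (C6, C7, C8 and C8a all O-substituted, plus C4a–C5) and the quinone ring (C2', C3', C4' and C5' all O-substituted, plus C1'–C6') are each a squarate C4O4 unit enlarged by two carbons. Ring A is at the hydroquinone level with O1 alkylated, and the other ring is at the quinone level.
2. Both six-membered carbocycles are disconnected together (C5–C6 and C1'–C2') to bis-cyclobutenone 15, an isomer of the target. Ring A comes from a spiro 4-alkoxy-4-alkenylcyclobutenone (alkene C4a=C5), and the quinone from a 4-hydroxy-4-alkynylcyclobutenone (alkyne C1'≡C6').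
3. 15 arises by O1–C2 ether closure of triol 13. 13 arises from a one-flask union of two molecules of dimethyl squarate 11 with the trilithiated C7 linchpin 10.
4. C3 is set in 10 by an auxiliary-controlled (Evans) benzyloxymethylation, and the acyl carbon is then converted into the alkyne.
5. Ring order: two purchased four-membered rings, then the oxane (step 8), then ring A and the quinone ring together by 4→6 ring expansion (step 9).

Key step: step 9

Assumption: 4-bromopent-4-enoic acid (1) is taken as a catalogue compound; the carbinol and spiro carbons of 13–15 form without control and are drawn without configuration, which does no harm because step 9 erases them.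

Step 1
Reactants: 1 4-bromopent-4-enoic acid; 2 (S)-4-benzyl-1,3-oxazolidin-2-one
Product: 4 (S)-4-benzyl-3-(4-bromopent-4-enoyl)-1,3-oxazolidin-2-one, via mixed pivalic anhydride 3 (not isolated)
Conditions: PivCl, Et3N, THF, −20 °C; then 2, LiCl, −20 °C → rt
Reagents that add atoms: none
Why: Standard N-acylation of an Evans oxazolidinone through the mixed pivalic anhydride, which is attacked at its less hindered acyl carbon while the vinyl bromide stays inert.

Step 2
Reactants: 4 imide
Product: 6 (S)-4-benzyl-3-[(R)-2-(benzyloxymethyl)-4-bromopent-4-enoyl]-1,3-oxazolidin-2-one, via chlorotitanium Z-enolate 5 (not isolated)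
Conditions: TiCl4, i-Pr2NEt, CH2Cl2, 0 °C; then BnOCH2Cl, 0 °C
Reagents that add atoms: benzyl chloromethyl ether, ClCOCc1ccccc1
Why: Evans titanium-enolate alkylation with an SN1-type electrophile, in which the chelated Z-enolate 5 is attacked on the face opposite the C4 benzyl group and so sets the future C3 as (R) in 6.

Step 3
Reactants: 6 alkylated imide
Product: 7 (S)-2-(benzyloxymethyl)-4-bromopent-4-en-1-ol
Conditions: LiBH4, MeOH (1 equiv), Et2O, 0 °C; aqueous work-up
Reagents that add atoms: none
Why: Reductive imide cleavage with LiBH4 takes place at the exocyclic carbonyl, returns the auxiliary, and leaves the vinyl bromide, benzyl ether and stereocentre untouched.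

Step 4
Reactants: 7 alcohol
Product: 8 (R)-2-(benzyloxymethyl)-4-bromopent-4-enal
Conditions: Dess–Martin periodinane, CH2Cl2, 0 °C → rt; used directly
Reagents that add atoms: none
Why: Dess–Martin oxidation is nearly neutral and stops at the aldehyde, so the α-stereocentre of the β-benzyloxy aldehyde should not epimerise.

Step 5
Reactants: 8 aldehyde
Product: 9 benzyl (S)-2-(2-bromoallyl)but-3-yn-1-yl ether
Conditions: dimethyl (1-diazo-2-oxopropyl)phosphonate, K2CO3, MeOH, 0 °C → rt
Reagents that add atoms: Ohira–Bestmann reagent, COP(=O)(OC)C(=[N+]=[N-])C(C)=O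
Why: The Ohira–Bestmann variant of the Seyferth–Gilbert homologation converts α-branched β-alkoxy aldehydes into terminal alkynes under mild carbonate conditions faster than they enolise, so the configuration is retained.

Step 6
Reactants: 9 benzyl ether
Product: 10 (S)-2-(2-bromoallyl)but-3-yn-1-ol [(2S)-4-bromo-2-ethynylpent-4-en-1-ol]
Conditions: BCl3, pentamethylbenzene, CH2Cl2, −78 °C; then H2O
Reagents that add atoms: none
Why: Lewis-acid debenzylation with a non-basic cation scavenger at −78 °C cleaves the primary benzyl ether and avoids the reductive conditions that the alkyne and vinyl bromide would not survive.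

Step 7
Reactants: 10 bromo-enynol; 11 dimethyl squarate (3,4-dimethoxycyclobut-3-ene-1,2-dione, 2 equiv)
Product: 13 4-hydroxy-4-[(3S)-3-(hydroxymethyl)-5-(1-hydroxy-2,3-dimethoxy-4-oxocyclobut-2-en-1-yl)hex-5-en-1-yn-1-yl]-2,3-dimethoxycyclobut-2-en-1-one (epimers at both carbinol carbons), via trilithio species 12 (not isolated)
Conditions: n-BuLi (2 equiv), THF, −78 °C; t-BuLi (2 equiv), −78 °C; cannulated into 11, THF, −78 °C; aq. NH4Cl, −78 °C
Reagents that add atoms: none
Why: This is 1,2-addition of organolithiums to a squarate carbonyl: O–H and C(sp)–H deprotonation followed by bromine–lithium exchange gives 12, whose vinyl and alkynyl carbanions each add once to a separate squarate under inverse addition while the lithium alkoxide stays idle at −78 °C, so the two new carbinol centres form unselectively and C3 is not touched.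

Step 8
Reactants: 13 triol
Product: 15 (7S)-7-[(1-hydroxy-2,3-dimethoxy-4-oxocyclobut-2-en-1-yl)ethynyl]-2,3-dimethoxy-9-methylidene-5-oxaspiro[3.5]non-2-en-1-one (epimers at C4 and at the carbinol carbon), via primary triflate 14 (not isolated)
Conditions: Tf2O (1 equiv), 2,6-di-tert-butyl-4-methylpyridine, CH2Cl2, −78 → 0 °C
Reagents that add atoms: none
Why: Selective sulfonylation of the only primary alcohol is followed by 6-exo-tet Williamson-type displacement by the allylic tertiary carbinol oxygen, whereas the propargylic carbinol cannot compete because its closure would place the alkyne in a six-membered ring; no bond to C7 changes.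

Step 9
Reactants: 15 spiro bis-cyclobutenone
Product: 18 (S)-5-(6-hydroxy-7,8-dimethoxychroman-3-yl)-2,3-dimethoxycyclohexa-2,5-diene-1,4-dione (target), via bis-ketene 16 (not isolated), via dienone diradical 17 (not isolated)
Conditions: degassed p-xylene (0.01 M), 138 °C, Ar
Reagents that add atoms: none
Why: Proposed new method: heat opens both cyclobutenones of 15 by conrotatory 4π electrocyclic cleavage (C6–C8a and C2'–C5') with the oxygen on the sp3 carbon (O1 of the spiro-oxane, OH of the carbinol) rotating outward, so that in bis-ketene 16 the methylidene C5 and the alkyne are turned inward toward their ketene carbons. The dienylketene, whose diene is held s-cis because C8=C8a and C4a=C5 are exocyclic on neighbouring oxane atoms, closes ring A by disrotatory 6π electrocyclisation (C5–C6) and enolises to the C6 phenol, which turns the spiro centre into C8a and the spiro-oxane into the fused chroman. The enynylketene closes the quinone ring by attack of ketene carbon C2' on the distal alkyne carbon C1' (Moore cyclisation, six-membered mode) to the σ,π-diradical of 17, and shift of the carbinol hydrogen to C6' delivers the quinone without any oxidant. The closest known reactions are the thermal ring expansions of acyclic 4-alkenyl-4-alkoxycyclobutenones to hydroquinone monoethers and of 4-alkynyl-4-hydroxycyclobutenones to benzoquinones (Moore rearrangement); new are the tying of ether oxygen and alkene into one spiro ring and the running of both modes in one molecule. No stereocentre is created: the uncontrolled spiro and carbinol centres become sp2, so all four diastereomers of 15 converge on one compound, and C3, a spectator under neutral conditions, keeps its (S) configuration. The step needs six- over five-membered closure of the diradical, secured by the non-radical-stabilising sec-alkyl group on C1', and a hydrogen shift faster than radical attack on C4a=C5 or ring A, favoured because the C3 substituent is equatorial on the oxane or chroman and cannot reach them without a ring flip, while high dilution suppresses intermolecular paths.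

**Compound list**
1 | 4-bromopent-4-enoic acid | C=C(Br)CCC(=O)O | starting material
2 | (S)-4-benzyl-1,3-oxazolidin-2-one | O=C1N[C@@H](Cc2ccccc2)CO1 | starting material
3 | 4-bromopent-4-enoic pivalic anhydride (not isolated) | C=C(Br)CCC(=O)OC(=O)C(C)(C)C | intermediate
4 | (S)-4-benzyl-3-(4-bromopent-4-enoyl)-1,3-oxazolidin-2-one | C=C(Br)CCC(=O)N1C(=O)OC[C@@H]1Cc1ccccc1 | intermediate
5 | chlorotitanium Z-enolate of 4 (not isolated) | C=C(Br)C/C=C(\O[Ti](Cl)(Cl)Cl)N1C(=O)OC[C@@H]1Cc1ccccc1 | intermediate
6 | (S)-4-benzyl-3-[(R)-2-(benzyloxymethyl)-4-bromopent-4-enoyl]-1,3-oxazolidin-2-one | O=C(N1C(=O)OC[C@@H]1Cc1ccccc1)[C@H](CC(Br)=C)COCc1ccccc1 | intermediate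
7 | (S)-2-(benzyloxymethyl)-4-bromopent-4-en-1-ol | OC[C@H](CC(Br)=C)COCc1ccccc1 | intermediate
8 | (R)-2-(benzyloxymethyl)-4-bromopent-4-enal | O=C[C@H](CC(Br)=C)COCc1ccccc1 | intermediate
9 | benzyl (S)-2-(2-bromoallyl)but-3-yn-1-yl ether | C#C[C@H](CC(Br)=C)COCc1ccccc1 | intermediate
10 | (S)-2-(2-bromoallyl)but-3-yn-1-ol | C#C[C@H](CC(Br)=C)CO | intermediate
11 | dimethyl squarate | COC1=C(OC)C(=O)C1=O | starting material
12 | trilithio derivative of 10 (alkoxide, acetylide, 2-lithioalkene; not isolated) | [Li]C#C[C@H](CC([Li])=C)CO[Li] | intermediate
13 | bis-adduct triol, (3S), epimers at both carbinol carbons | COC1=C(OC)C(O)(C#C[C@H](CC(=C)C2(O)C(OC)=C(OC)C2=O)CO)C1=O | intermediate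
14 | primary triflate of 13 (not isolated) | COC1=C(OC)C(O)(C#C[C@H](CC(=C)C2(O)C(OC)=C(OC)C2=O)COS(=O)(=O)C(F)(F)F)C1=O | intermediate
15 | (7S)-spiro-oxane bis-cyclobutenone | COC1=C(OC)C(O)(C#C[C@H]2COC3(C(=C)C2)C(OC)=C(OC)C3=O)C1=O | intermediate
16 | bis-ketene (dienylketene plus enynylketene; not isolated) | COC(=C=O)/C(OC)=C(/O)C#C[C@H]1CO/C(=C(\OC)C(OC)=C=O)C(=C)C1 | intermediate
17 | ring-A cyclohexadienone carrying the ring-B σ,π-diradical (not isolated) | COc1c(OC)c(O)[c]c([C@H]2COC3=C(CC(=O)C(OC)=C3OC)C2)c1[O] | intermediate
18 | (S)-5-(6-hydroxy-7,8-dimethoxychroman-3-yl)-2,3-dimethoxycyclohexa-2,5-diene-1,4-dione | COC1=C(OC)C(=O)C([C@H]2COc3c(cc(O)c(OC)c3OC)C2)=CC1=O | target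

**Step count:** 9 steps in total; longest linear sequence 9 steps (1 → 18).

**Steps most likely to fail**

Step 9 (Proposed new method). The ring-B σ-radical may be intercepted by the exocyclic alkene or by the new arene before the hydrogen shift. A ketene may be captured by a tertiary hydroxyl group. Part of the diradical may close in the five-membered mode.

The fallback separates the two ring expansions and uses only known acyclic variants. It sets out from 10 and returns at 18.
- 10 is doubly deprotonated (n-BuLi) and silylated with TMSCl to the O,C-bis(trimethylsilyl) derivative F1.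
- Bromine–lithium exchange (t-BuLi), addition to one equivalent of 11, and a mildly acidic work-up that also removes the O-silyl group give the alkenyl carbinol diol F2.
- Selective tosylation of the primary alcohol (TsCl, pyridine) gives the tosylate F3.
- Thermolysis in toluene, the known ring expansion of 4-alkenyl-4-hydroxycyclobutenones, gives the hydroquinone tosylate F4.
- K2CO3 in degassed MeOH closes the chroman by phenoxide displacement, which only the C8a hydroxyl can reach, and removes the C-silyl group to give the ethynylchromanol F5.
- Double deprotonation (n-BuLi) and addition to 11 give the alkynyl carbinol F6, whose thermolysis in p-xylene is a standard Moore rearrangement to 18.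

Step 7. Bromine–lithium exchange may be incomplete, or the trilithio species may aggregate, so that only one terminus adds. The primary alkoxide may exchange a squarate methoxy group. Two carbanions may add to one squarate.

The fallback removes the alkoxide from the polyanion by a protecting-group detour. It sets out from 10 and returns at 13.
- TBSCl and imidazole give the silyl ether F7.
- n-BuLi (1 equiv) and then t-BuLi (2 equiv) give a dianion only, which adds to two equivalents of 11 to give the silyl-protected bis-adduct F8.
- Buffered HF·pyridine releases 13.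

Step 8. Sulfonylation may stray to a tertiary carbinol, followed by ionisation and loss of methanol to a cyclobutenedione. Closure by the weakly nucleophilic tertiary hydroxyl may also be slow enough for the triflate to decompose.

The fallback replaces sulfonate solvolysis by halide activation with silver assistance. It sets out from 13 and returns at 15.
- Appel iodination (I2, PPh3, imidazole) of the primary alcohol gives the primary iodide F9.
- Ag2O in MeCN in the dark, the conditions used for O-alkylation of 4-hydroxycyclobutenones with alkyl halides, closes the oxane to 15.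

**Further compounds**
F1 | step 9 | (S)-[3-(2-bromoallyl)-4-(trimethylsilyloxy)but-1-yn-1-yl]trimethylsilane | C[Si](C)(C)C#C[C@H](CC(Br)=C)CO[Si](C)(C)C
F2 | step 9 | 4-hydroxy-4-[(4S)-4-(hydroxymethyl)-6-(trimethylsilyl)hex-1-en-5-yn-2-yl]-2,3-dimethoxycyclobut-2-en-1-one | C[Si](C)(C)C#C[C@H](CC(=C)C1(O)C(OC)=C(OC)C1=O)CO
F3 | step 9 | primary tosylate of F2 | C[Si](C)(C)C#C[C@H](CC(=C)C1(O)C(OC)=C(OC)C1=O)COS(=O)(=O)c1ccc(C)cc1
F4 | step 9 | (S)-2-[(2,5-dihydroxy-3,4-dimethoxyphenyl)methyl]-4-(trimethylsilyl)but-3-yn-1-yl tosylate | C[Si](C)(C)C#C[C@H](Cc1cc(O)c(OC)c(OC)c1O)COS(=O)(=O)c1ccc(C)cc1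
F5 | step 9 | (S)-3-ethynyl-7,8-dimethoxychroman-6-ol | C#C[C@H]1COc2c(cc(O)c(OC)c2OC)C1
F6 | step 9 | 4-hydroxy-4-{[(S)-6-hydroxy-7,8-dimethoxychroman-3-yl]ethynyl}-2,3-dimethoxycyclobut-2-en-1-one | COC1=C(OC)C(O)(C#C[C@H]2COc3c(cc(O)c(OC)c3OC)C2)C1=O
F7 | step 7 | (S)-{[2-(2-bromoallyl)but-3-yn-1-yl]oxy}(tert-butyl)dimethylsilane | C#C[C@H](CC(Br)=C)CO[Si](C)(C)C(C)(C)C
F8 | step 7 | tert-butyldimethylsilyl ether of 13 at the primary oxygen | COC1=C(OC)C(O)(C#C[C@H](CC(=C)C2(O)C(OC)=C(OC)C2=O)CO[Si](C)(C)C(C)(C)C)C1=O
F9 | step 8 | primary iodide derived from 13 | COC1=C(OC)C(O)(C#C[C@H](CC(=C)C2(O)C(OC)=C(OC)C2=O)CI)C1=O
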